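**Plan**

1. Labels: the upper dihydrobenzofuran is O1, C2, C3, C3a–C7a on ring A (C4 carries the styryl group, C6 the OH). The lower one is O1', C2', C3', C3a'–C7a' on ring B (C7' is bonded to C2).
2. Cuts: (a) the C4–vinyl bond (Heck; C4 carries bromine until then); (b) C2–C3 of the upper dihydrofuran ring, back to an aryl benzyl ether O1–CH2–C7' and a carbene at C3; (c) the O1–CH2 bond (Mitsunobu) between a ring A benzophenone and the C7' hydroxymethyl derivative of the lower dihydrobenzofuran; (d) C2'–C3' of the lower ring in the same way.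
3. Forward: lower dihydrofuran ring by C–H insertion, acid equilibration to trans, C7' hydroxymethyl, ether to the ring A ketone, hydrazone, C–H insertion closing the upper dihydrofuran ring (the last ring), O-demethylation with C2 equilibration, acetylation, Heck, deacetylation.
4. Enabling feature: C2 is α to O1 and benzylic to a ring with oxygen ortho (O1') and para (C4'–O), and as a CH2 group it sits 1,5 to C3 across ring A, so a donor/donor carbene at C3 inserts into that C–H bond. The same two oxygens let O1–C2 ionize reversibly, so C2 settles trans. Bromine at C4 blocks the other flank of the carbene, keeps an alkene away from it and later is the Heck handle.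
5. Stereochemistry: C3 and C3' come from the chiral dirhodium carboxylate (catalyst control); C2 and C2' from thermodynamic equilibration to trans; the E-alkene from the Heck reaction.

Key step: step 12

Assumption: the S antipode of Rh2(PTAD)4 (PTAD = N-phthaloyl-(1-adamantyl)glycinate) is written for the 3S sense of insertion; if a model ether shows the opposite sense, the R antipode is used in steps 5 and 12 and nothing else changes. Grignard reagent 2 is taken as its commercial THF solution.

**Route**

Step 1
Reactants: 1 3-bromo-2,6-dimethoxybenzoic acid; 2 3,5-dimethoxyphenylmagnesium chloride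
Product: 4 (3-bromo-2,6-dimethoxyphenyl)(3,5-dimethoxyphenyl)methanone, via 3-bromo-2,6-dimethoxybenzoyl chloride 3 (not isolated)
Conditions: (COCl)2, DMF (cat.), CH2Cl2, 0 °C → rt, evaporate; then 2, THF, −78 → 0 °C
Reagents that add atoms: oxalyl chloride, O=C(Cl)C(Cl)=O (gives the chlorine of intermediate 3; no atom of it remains in 4)
Why: Nucleophilic acyl substitution of an acid chloride by an aryl Grignard reagent; the ketone formed has two ortho substituents and should be too hindered for a second addition at low temperature.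

Step 2
Reactants: 4 (3-bromo-2,6-dimethoxyphenyl)(3,5-dimethoxyphenyl)methanone
Product: 5 (3-bromo-2-hydroxy-6-methoxyphenyl)(3,5-dimethoxyphenyl)methanone
Conditions: BCl3 (1.2 equiv), CH2Cl2, −78 → 0 °C; H2O
Reagents that add atoms: none
Why: Chelation-directed Lewis acid ether cleavage: both methoxy groups are ortho to the ketone, but the one wedged between bromine and the aroyl group is twisted out of conjugation, so it is the stronger donor to boron and is expected to be cleaved first, after which the boron chelate protects the other.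

Step 3
Reactants: 5 (3-bromo-2-hydroxy-6-methoxyphenyl)(3,5-dimethoxyphenyl)methanone; 6 2,4-dimethoxybenzyl alcohol
Product: 7 {3-bromo-2-[(2,4-dimethoxybenzyl)oxy]-6-methoxyphenyl}(3,5-dimethoxyphenyl)methanone
Conditions: PPh3, DIAD, THF, 0 °C → rt
Reagents that add atoms: none
Why: Mitsunobu etherification, in which the acidic, hydrogen-bonded phenol is alkylated by the oxyphosphonium salt of a primary, electron-rich benzylic alcohol.

Step 4
Reactants: 7 {3-bromo-2-[(2,4-dimethoxybenzyl)oxy]-6-methoxyphenyl}(3,5-dimethoxyphenyl)methanone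
Product: 8 hydrazone of 7 (N-unsubstituted; either C=N geometry serves)
Conditions: N2H4·H2O (excess), AcOH (cat.), n-BuOH, 110 °C, sealed tube
Reagents that add atoms: hydrazine hydrate, NN.O
Why: Condensation of a ketone with hydrazine; the di-ortho-substituted carbonyl needs excess reagent and heat, and no strong base is present that could start a Wolff–Kishner reduction.

Step 5
Reactants: 8 hydrazone of 7
Product: 10 (2R,3S)-7-bromo-2-(2,4-dimethoxyphenyl)-3-(3,5-dimethoxyphenyl)-4-methoxy-2,3-dihydro-1-benzofuran (cis), via diaryldiazomethane 9 (not isolated)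
Conditions: MnO2, CH2Cl2, 0 °C, filter; filtrate added slowly to Rh2(S-PTAD)4 (1 mol %), CH2Cl2, −20 → 0 °C
Reagents that add atoms: none
Why: Hydrazone oxidation to the diazo compound and dirhodium-catalysed intramolecular 1,5 C–H insertion of the donor/donor carbene into the O–CH2–aryl group, which is α to oxygen and benzylic to the 2,4-dimethoxyphenyl ring and so far more reactive than the methoxy C–H on the other flank; the chiral carboxylate ligands should set C3' (S) and the concerted insertion should give the cis ring (C2' R).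

Step 6
Reactants: 10 the cis (2R,3S) dihydrobenzofuran
Product: 11 (2S,3S)-7-bromo-2-(2,4-dimethoxyphenyl)-3-(3,5-dimethoxyphenyl)-4-methoxy-2,3-dihydro-1-benzofuran (trans)
Conditions: TFA (2 vol %), CH2Cl2 (dilute), 0 °C
Reagents that add atoms: none
Why: Acid-mediated epimerization: the O1'–C2' bond ionizes reversibly to a 2,4-dimethoxybenzyl cation that is recaptured by the tethered phenol, so C2' should equilibrate to the more stable trans arrangement while C3', which has no leaving group, keeps its configuration.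

Step 7
Reactants: 11 the trans (2S,3S) bromide
Product: 12 [(2S,3S)-2-(2,4-dimethoxyphenyl)-3-(3,5-dimethoxyphenyl)-4-methoxy-2,3-dihydro-1-benzofuran-7-yl]methanol
Conditions: Bu3SnCH2OH, Pd(PPh3)4 (5 mol %), 1,4-dioxane, 100 °C
Reagents that add atoms: (tributylstannyl)methanol, OC[Sn](CCCC)(CCCC)CCCC
Why: Migita–Kosugi–Stille coupling of the aryl bromide with a hydroxymethyl stannane, whose α-oxygen speeds transmetalation; the ring stereocenters are not involved.

Step 8
Reactants: 13 1-bromo-3,5-dimethoxybenzene; 14 3,5-dimethoxybenzoyl chloride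
Product: 15 (2-bromo-4,6-dimethoxyphenyl)(3,5-dimethoxyphenyl)methanone
Conditions: AlCl3 (1.2 equiv), CH2Cl2, 0 °C → rt
Reagents that add atoms: none
Why: Friedel–Crafts acylation; attack should occur para to one methoxy group and ortho to the other (next to bromine) and not at the position flanked by both methoxy groups, the usual preference of 1,3-dimethoxyarenes.

Step 9
Reactants: 15 (2-bromo-4,6-dimethoxyphenyl)(3,5-dimethoxyphenyl)methanone
Product: 16 (2-bromo-6-hydroxy-4-methoxyphenyl)(3,5-dimethoxyphenyl)methanone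
Conditions: BCl3 (1.2 equiv), CH2Cl2, −78 → 0 °C; H2O
Reagents that add atoms: none
Why: Chelation-directed cleavage by BCl3 of the only methoxy group ortho to the ketone; the para methoxy group and those of the other ring are not chelated and should stay.

Step 10
Reactants: 16 (2-bromo-6-hydroxy-4-methoxyphenyl)(3,5-dimethoxyphenyl)methanone; 12 the benzylic alcohol of the lower dihydrobenzofuran
Product: 17 (2-bromo-6-{[(2S,3S)-2-(2,4-dimethoxyphenyl)-3-(3,5-dimethoxyphenyl)-4-methoxy-2,3-dihydro-1-benzofuran-7-yl]methoxy}-4-methoxyphenyl)(3,5-dimethoxyphenyl)methanone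
Conditions: PPh3, DIAD, THF, 0 °C → rt
Reagents that add atoms: none
Why: Mitsunobu etherification of an ortho-acyl phenol with a primary benzylic alcohol, which joins the two halves through the O1–CH2 bond without touching the existing stereocenters.

Step 11
Reactants: 17 the ether ketone
Product: 18 hydrazone of 17 (N-unsubstituted; either C=N geometry serves)
Conditions: N2H4·H2O (excess), AcOH (cat.), n-BuOH, 110 °C, sealed tube
Reagents that add atoms: hydrazine hydrate, NN.O
Why: Condensation of a ketone with hydrazine under forcing, base-free conditions, as in step 4; the electron-rich aryl bromide is not open to nucleophilic substitution.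

Step 12
Reactants: 18 hydrazone of 17
Product: 20 (2R,3S)-4-bromo-2-[(2S,3S)-2-(2,4-dimethoxyphenyl)-3-(3,5-dimethoxyphenyl)-4-methoxy-2,3-dihydro-1-benzofuran-7-yl]-3-(3,5-dimethoxyphenyl)-6-methoxy-2,3-dihydro-1-benzofuran (upper ring cis), via diaryldiazomethane 19 (not isolated)
Conditions: MnO2, CH2Cl2, 0 °C, filter; filtrate added slowly to Rh2(S-PTAD)4 (1–2 mol %), CH2Cl2, −20 → 0 °C
Reagents that add atoms: none
Why: MnO2 dehydrogenates the hydrazone to diaryldiazomethane 19, which loses N2 on Rh2(S-PTAD)4 to give a donor/donor rhodium carbene at C3; this inserts into one C–H bond of the O1–CH2–C7' group through a concerted, asynchronous three-centre transition state with hydride-transfer character, forming the C2–C3 bond. The closest known reaction type is the enantioselective intramolecular C–H insertion of donor/donor carbenes made from 2-(benzyloxy)benzophenone hydrazones, which gives 2,3-diaryl-2,3-dihydrobenzofurans. The upper dihydrofuran ring closes by 1,5 C–H insertion, through a five-membered cyclic transition state over C3, C3a, C7a, O1 and C2. C3 (S) should be set by the chiral carboxylate ligands, which choose the face of the carbene and are expected to override the distant C2' and C3' centres; C2 arises cis to the C3 aryl group (R) from the same transition state and is corrected in step 13. The step needs chemoselectivity for insertion over azine formation and over attack on the electron-rich arenes, and site selectivity for this one C–H bond. The substrate secures both: the bond is α to oxygen, benzylic to an ortho,para-dioxygenated ring and held 1,5 to the carbene by ring A, the other flank of the carbene carries bromine and no C–H bond, no alkene is present yet, and slow addition keeps the diazo concentration low.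

Step 13
Reactants: 20 the octamethyl ether with the cis upper ring
Product: 21 (2S,3S)-4-bromo-2-[(2S,3S)-2-(2,4-dihydroxyphenyl)-3-(3,5-dihydroxyphenyl)-4-hydroxy-2,3-dihydro-1-benzofuran-7-yl]-3-(3,5-dihydroxyphenyl)-2,3-dihydro-1-benzofuran-6-ol (octaphenol, both rings trans)
Conditions: BBr3 (20 equiv), CH2Cl2, −78 °C → rt; MeOH, then H2O
Reagents that add atoms: none
Why: Lewis acid cleavage of all eight aryl methyl ethers; under these conditions the O1–C2 bond, whose C2 aryl group has oxygen ortho and para, should open reversibly to a quinone-methide-type cation and reclose to the thermodynamically preferred trans ring, while C3 is untouched and the lower ring is already at its trans equilibrium geometry.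

Step 14
Reactants: 21 the octaphenol bromide
Product: 22 octaacetate of 21
Conditions: Ac2O, pyridine, DMAP (cat.), rt
Reagents that add atoms: acetic anhydride, CC(=O)OC(C)=O
Why: Peracetylation of phenols under nucleophilic catalysis should give an air-stable octaacetate that can be chromatographed and whose aryl bromide is less electron-rich for oxidative addition.

Step 15
Reactants: 22 the octaacetate bromide; 23 4-acetoxystyrene
Product: 24 nonaacetate of the target
Conditions: Pd(OAc)2 (5 mol %), P(o-tol)3 (12 mol %), NaOAc, DMA, 110 °C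
Reagents that add atoms: none
Why: Mizoroki–Heck reaction: oxidative addition of zerovalent palladium to the aryl bromide, syn insertion at the terminal carbon of the styrene and syn β-hydride elimination should give the E-stilbene, and acetate as the base cannot scramble the aryl acetates.

Step 16
Reactants: 24 the nonaacetate
Product: 25 (2S,3S)-2-[(2S,3S)-2-(2,4-dihydroxyphenyl)-3-(3,5-dihydroxyphenyl)-4-hydroxy-2,3-dihydro-1-benzofuran-7-yl]-3-(3,5-dihydroxyphenyl)-4-[(E)-2-(4-hydroxyphenyl)ethenyl]-2,3-dihydro-1-benzofuran-6-ol (CNP0397447.1)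
Conditions: K2CO3 (cat.), MeOH (degassed), 0 °C → rt, under argon; acidic ion-exchange resin
Reagents that add atoms: none
Why: Zemplén-type methanolysis of the nine aryl acetates under mild base, with no acid that could protonate the stilbene; any ring opening through a para-phenoxide is reversible and should return the trans rings.

**Compound list**

1 | 3-bromo-2,6-dimethoxybenzoic acid | COc1ccc(Br)c(OC)c1C(=O)O | starting material
2 | 3,5-dimethoxyphenylmagnesium chloride | COc1cc(OC)cc([Mg]Cl)c1 | starting material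
3 | 3-bromo-2,6-dimethoxybenzoyl chloride | COc1ccc(Br)c(OC)c1C(Cl)=O | intermediate
4 | (3-bromo-2,6-dimethoxyphenyl)(3,5-dimethoxyphenyl)methanone | COc1cc(OC)cc(c1)C(=O)c1c(OC)ccc(Br)c1OC | intermediate
5 | (3-bromo-2-hydroxy-6-methoxyphenyl)(3,5-dimethoxyphenyl)methanone | COc1cc(OC)cc(c1)C(=O)c1c(OC)ccc(Br)c1O | intermediate
6 | 2,4-dimethoxybenzyl alcohol | COc1ccc(CO)c(OC)c1 | starting material
7 | {3-bromo-2-[(2,4-dimethoxybenzyl)oxy]-6-methoxyphenyl}(3,5-dimethoxyphenyl)methanone | COc1cc(OC)cc(c1)C(=O)c1c(OC)ccc(Br)c1OCc1ccc(OC)cc1OC | intermediate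
8 | hydrazone of 7 | COc1cc(OC)cc(c1)C(=NN)c1c(OC)ccc(Br)c1OCc1ccc(OC)cc1OC | intermediate
9 | 1-bromo-3-[diazo(3,5-dimethoxyphenyl)methyl]-2-[(2,4-dimethoxybenzyl)oxy]-4-methoxybenzene | COc1cc(OC)cc(c1)C(=[N+]=[N-])c1c(OC)ccc(Br)c1OCc1ccc(OC)cc1OC | intermediate
10 | (2R,3S)-7-bromo-2-(2,4-dimethoxyphenyl)-3-(3,5-dimethoxyphenyl)-4-methoxy-2,3-dihydro-1-benzofuran (cis) | Brc1ccc(OC)c2c1O[C@@H](c1ccc(OC)cc1OC)[C@H]2c1cc(OC)cc(OC)c1 | intermediate
11 | (2S,3S)-7-bromo-2-(2,4-dimethoxyphenyl)-3-(3,5-dimethoxyphenyl)-4-methoxy-2,3-dihydro-1-benzofuran (trans) | Brc1ccc(OC)c2c1O[C@H](c1ccc(OC)cc1OC)[C@H]2c1cc(OC)cc(OC)c1 | intermediate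
12 | [(2S,3S)-2-(2,4-dimethoxyphenyl)-3-(3,5-dimethoxyphenyl)-4-methoxy-2,3-dihydro-1-benzofuran-7-yl]methanol | OCc1ccc(OC)c2c1O[C@H](c1ccc(OC)cc1OC)[C@H]2c1cc(OC)cc(OC)c1 | intermediate
13 | 1-bromo-3,5-dimethoxybenzene | COc1cc(Br)cc(OC)c1 | starting material
14 | 3,5-dimethoxybenzoyl chloride | COc1cc(OC)cc(c1)C(Cl)=O | starting material
15 | (2-bromo-4,6-dimethoxyphenyl)(3,5-dimethoxyphenyl)methanone | COc1cc(OC)cc(c1)C(=O)c1c(Br)cc(OC)cc1OC | intermediate
16 | (2-bromo-6-hydroxy-4-methoxyphenyl)(3,5-dimethoxyphenyl)methanone | COc1cc(OC)cc(c1)C(=O)c1c(Br)cc(OC)cc1O | intermediate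
17 | (2-bromo-6-{[(2S,3S)-2-(2,4-dimethoxyphenyl)-3-(3,5-dimethoxyphenyl)-4-methoxy-2,3-dihydro-1-benzofuran-7-yl]methoxy}-4-methoxyphenyl)(3,5-dimethoxyphenyl)methanone | COc1cc(OC)cc(c1)C(=O)c1c(Br)cc(OC)cc1OCc1ccc(OC)c2c1O[C@H](c1ccc(OC)cc1OC)[C@H]2c1cc(OC)cc(OC)c1 | intermediate
18 | hydrazone of 17 | COc1cc(OC)cc(c1)C(=NN)c1c(Br)cc(OC)cc1OCc1ccc(OC)c2c1O[C@H](c1ccc(OC)cc1OC)[C@H]2c1cc(OC)cc(OC)c1 | intermediate
19 | (2S,3S)-7-({3-bromo-2-[diazo(3,5-dimethoxyphenyl)methyl]-5-methoxyphenoxy}methyl)-2-(2,4-dimethoxyphenyl)-3-(3,5-dimethoxyphenyl)-4-methoxy-2,3-dihydro-1-benzofuran | COc1cc(OC)cc(c1)C(=[N+]=[N-])c1c(Br)cc(OC)cc1OCc1ccc(OC)c2c1O[C@H](c1ccc(OC)cc1OC)[C@H]2c1cc(OC)cc(OC)c1 | intermediate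
20 | (2R,3S)-4-bromo-2-[(2S,3S)-2-(2,4-dimethoxyphenyl)-3-(3,5-dimethoxyphenyl)-4-methoxy-2,3-dihydro-1-benzofuran-7-yl]-3-(3,5-dimethoxyphenyl)-6-methoxy-2,3-dihydro-1-benzofuran (upper ring cis) | Brc1cc(OC)cc2c1[C@H](c1cc(OC)cc(OC)c1)[C@H](c1ccc(OC)c3c1O[C@H](c1ccc(OC)cc1OC)[C@H]3c1cc(OC)cc(OC)c1)O2 | intermediate
21 | (2S,3S)-4-bromo-2-[(2S,3S)-2-(2,4-dihydroxyphenyl)-3-(3,5-dihydroxyphenyl)-4-hydroxy-2,3-dihydro-1-benzofuran-7-yl]-3-(3,5-dihydroxyphenyl)-2,3-dihydro-1-benzofuran-6-ol | Brc1cc(O)cc2c1[C@H](c1cc(O)cc(O)c1)[C@@H](c1ccc(O)c3c1O[C@H](c1ccc(O)cc1O)[C@H]3c1cc(O)cc(O)c1)O2 | intermediate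
22 | octaacetate of 21 | Brc1cc(OC(C)=O)cc2c1[C@H](c1cc(OC(C)=O)cc(OC(C)=O)c1)[C@@H](c1ccc(OC(C)=O)c3c1O[C@H](c1ccc(OC(C)=O)cc1OC(C)=O)[C@H]3c1cc(OC(C)=O)cc(OC(C)=O)c1)O2 | intermediate
23 | 4-acetoxystyrene | CC(=O)Oc1ccc(C=C)cc1 | starting material
24 | nonaacetate of the target | CC(=O)Oc1ccc(/C=C/c2cc(OC(C)=O)cc3c2[C@H](c2cc(OC(C)=O)cc(OC(C)=O)c2)[C@@H](c2ccc(OC(C)=O)c4c2O[C@H](c2ccc(OC(C)=O)cc2OC(C)=O)[C@H]4c2cc(OC(C)=O)cc(OC(C)=O)c2)O3)cc1 | intermediate
25 | (2S,3S)-2-[(2S,3S)-2-(2,4-dihydroxyphenyl)-3-(3,5-dihydroxyphenyl)-4-hydroxy-2,3-dihydro-1-benzofuran-7-yl]-3-(3,5-dihydroxyphenyl)-4-[(E)-2-(4-hydroxyphenyl)ethenyl]-2,3-dihydro-1-benzofuran-6-ol | Oc1ccc(/C=C/c2cc(O)cc3c2[C@H](c2cc(O)cc(O)c2)[C@@H](c2ccc(O)c4c2O[C@H](c2ccc(O)cc2O)[C@H]4c2cc(O)cc(O)c2)O3)cc1 | target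

**Count and risks**

Total step count: 16. Longest linear sequence: 14 steps (steps 1–7, then 10–16); steps 8–9 form the short branch.

Steps most likely to fail:

1. Step 12. The carbene carbon is flanked by bromine and the alkoxy group, so loss of N2 and insertion may be slow and azine formation or attack on the electron-rich arenes may take over. The chiral lower half may also be mismatched with the catalyst and give poor facial selectivity at C3.
Fallback, setting out from 16 and 12 and returning at 21: ketone 16 is reduced (NaBH4, MeOH) to the racemic benzhydrol (2-bromo-6-hydroxy-4-methoxyphenyl)(3,5-dimethoxyphenyl)methanol F1. This is converted with 4-methylbenzenesulfinic acid (CH2Cl2, rt) into the sulfone 3-bromo-2-[(3,5-dimethoxyphenyl)(4-methylbenzenesulfonyl)methyl]-5-methoxyphenol F2, a base-triggered precursor of the ortho-quinone methide of ring A. Alcohol 12 is turned with tetrahydrothiophene and HBF4·OEt2 (CH2Cl2, 0 °C) into the benzylic sulfonium tetrafluoroborate 1-{[(2S,3S)-2-(2,4-dimethoxyphenyl)-3-(3,5-dimethoxyphenyl)-4-methoxy-2,3-dihydro-1-benzofuran-7-yl]methyl}thiolan-1-ium tetrafluoroborate F3. With Cs2CO3 in CH2Cl2, F2 should lose sulfinate to the ortho-quinone methide, the ylide of F3 should add to its exocyclic carbon (C3), and the phenoxide should displace tetrahydrothiophene at C2. This (4+1) annulation is a known way to trans-2,3-disubstituted dihydrobenzofurans. It should give the trans octamethyl ether (2S,3S)-4-bromo-2-[(2S,3S)-2-(2,4-dimethoxyphenyl)-3-(3,5-dimethoxyphenyl)-4-methoxy-2,3-dihydro-1-benzofuran-7-yl]-3-(3,5-dimethoxyphenyl)-6-methoxy-2,3-dihydro-1-benzofuran F4 together with its 2R,3R ring diastereomer. The two would be separated by chromatography, since C3 is then not under catalyst control. F4 is demethylated as in step 13 to 21.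

2. Step 13. During the long exposure to BBr3 the ring-opened C2 cation may lose the C3 proton (elimination to a triarylethene, which would erase C3) or alkylate a resorcinol ring of another molecule.
Fallback, setting out from 20 and returning at 21: the ether cleavage is run only as a deprotection (BBr3, CH2Cl2, −78 → −20 °C, short contact, cold MeOH quench) and is allowed to give the octaphenol with the upper ring still cis, (2R,3S)-4-bromo-2-[(2S,3S)-2-(2,4-dihydroxyphenyl)-3-(3,5-dihydroxyphenyl)-4-hydroxy-2,3-dihydro-1-benzofuran-7-yl]-3-(3,5-dihydroxyphenyl)-2,3-dihydro-1-benzofuran-6-ol F5. C2 is then corrected in a separate base-mediated step (K2CO3, degassed MeOH, 40 °C). The C4' phenoxide, para to C2, should expel O1 to a para-quinone methide and the ring A phenoxide should add back (retro-oxa-Michael and oxa-Michael), leading to the trans compound 21 without a cation at C2.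

3. Step 11. Hydrazine may fail to condense at the carbonyl group, which is shielded by bromine on one side and the large ether on the other, or may do so only under heating that degrades the material.
Fallback, setting out from 17 and returning at 18: 17 is condensed with 1,2-bis(tert-butyldimethylsilyl)hydrazine under Sc(OTf)3 catalysis (CHCl3, 55 °C), a silyl-transfer condensation suited to hindered ketones, to give the N-(tert-butyldimethylsilyl)hydrazone of 17 F6. Bu4NF in THF at 0 °C then frees hydrazone 18 just before the oxidation.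

**Further compounds**

F1 | step 12 | (2-bromo-6-hydroxy-4-methoxyphenyl)(3,5-dimethoxyphenyl)methanol (racemic) | COc1cc(OC)cc(c1)C(O)c1c(Br)cc(OC)cc1O
F2 | step 12 | 3-bromo-2-[(3,5-dimethoxyphenyl)(4-methylbenzenesulfonyl)methyl]-5-methoxyphenol (racemic) | COc1cc(OC)cc(c1)C(c1c(Br)cc(OC)cc1O)S(=O)(=O)c1ccc(C)cc1
F3 | step 12 | 1-{[(2S,3S)-2-(2,4-dimethoxyphenyl)-3-(3,5-dimethoxyphenyl)-4-methoxy-2,3-dihydro-1-benzofuran-7-yl]methyl}thiolan-1-ium tetrafluoroborate | F[B-](F)(F)F.C(c1ccc(OC)c2c1O[C@H](c1ccc(OC)cc1OC)[C@H]2c1cc(OC)cc(OC)c1)[S+]1CCCC1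
F4 | step 12 | (2S,3S)-4-bromo-2-[(2S,3S)-2-(2,4-dimethoxyphenyl)-3-(3,5-dimethoxyphenyl)-4-methoxy-2,3-dihydro-1-benzofuran-7-yl]-3-(3,5-dimethoxyphenyl)-6-methoxy-2,3-dihydro-1-benzofuran (upper ring trans) | Brc1cc(OC)cc2c1[C@H](c1cc(OC)cc(OC)c1)[C@@H](c1ccc(OC)c3c1O[C@H](c1ccc(OC)cc1OC)[C@H]3c1cc(OC)cc(OC)c1)O2
F5 | step 13 | (2R,3S)-4-bromo-2-[(2S,3S)-2-(2,4-dihydroxyphenyl)-3-(3,5-dihydroxyphenyl)-4-hydroxy-2,3-dihydro-1-benzofuran-7-yl]-3-(3,5-dihydroxyphenyl)-2,3-dihydro-1-benzofuran-6-ol (upper ring cis) | Brc1cc(O)cc2c1[C@H](c1cc(O)cc(O)c1)[C@H](c1ccc(O)c3c1O[C@H](c1ccc(O)cc1O)[C@H]3c1cc(O)cc(O)c1)O2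
F6 | step 11 | N-(tert-butyldimethylsilyl)hydrazone of 17 | COc1cc(OC)cc(c1)C(=NN[Si](C)(C)C(C)(C)C)c1c(Br)cc(OC)cc1OCc1ccc(OC)c2c1O[C@H](c1ccc(OC)cc1OC)[C@H]2c1cc(OC)cc(OC)c1
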